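The isoflavanone is cut back to its isoflavone and then at C3, the one atom of the pyranone ring (O1–C2–C3–C4–C4a–C8a) that carries the chromene B-ring and lies between C2 and the C4 carbonyl. Removing it leaves the furan ring of a 3-silyloxybenzofuran, whose O–C=C–OSi enol ether is an ideal carbene acceptor. In the key step an aryl(chloro)carbene, released from a chlorodiazirine that already holds the 2,2-dimethylchromene, is inserted into that bond. Cyclopropanation and cyclopropyl-to-allyl opening expand the five-membered ring to the six-membered one and join both halves in one operation. C3 is then made stereogenic (R) by 1,4-reduction and Pd-catalysed decarboxylative asymmetric protonation.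

Key step: step 7

Remark: the configuration drawn corresponds to 3R, and 4,6-dihydroxy-1-benzofuran-3(2H)-one is taken as a purchasable starting material.

Step 1
Reactants: 1 4,6-dihydroxy-1-benzofuran-3(2H)-one
Product: 2 3,4,6-tris(tert-butyldimethylsilyloxy)-1-benzofuran
Conditions: TBSOTf (3.3 equiv), Et3N, CH2Cl2, 0 °C → rt
Reagents that add atoms: tert-butyldimethylsilyl trifluoromethanesulfonate, CC(C)(C)[Si](C)(C)OS(=O)(=O)C(F)(F)F
Why: Soft enolisation and O-silylation should cap both phenols and trap the aromatic enol form of the benzofuranone as its 3-silyl enol ether.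

Step 2
Reactants: 3 4-bromobenzene-1,3-diol
Product: 4 2-bromo-5-(triisopropylsilyloxy)phenol
Conditions: TIPSCl (1.0 equiv), imidazole, CH2Cl2, −20 → 0 °C
Reagents that add atoms: chlorotriisopropylsilane, CC(C)[Si](Cl)(C(C)C)C(C)C
Why: Regioselective phenol silylation, in which the bulky silyl chloride should take the unhindered hydroxyl para to bromine while the hydroxyl ortho to bromine is shielded and reacts more slowly.

Step 3
Reactants: 4 2-bromo-5-(triisopropylsilyloxy)phenol; 5 3-chloro-3-methylbut-1-yne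
Product: 6 [4-bromo-3-(2-methylbut-3-yn-2-yloxy)phenoxy]triisopropylsilane
Conditions: CuCl2·2H2O (cat.), DBU, MeCN, 0 °C
Reagents that add atoms: none
Why: Copper-catalysed propargylic etherification should alkylate the remaining hindered phenol with the tertiary propargylic chloride under a mild base that leaves the aryl silyl ether intact.

Step 4
Reactants: 6 [4-bromo-3-(2-methylbut-3-yn-2-yloxy)phenoxy]triisopropylsilane
Product: 8 8-bromo-2,2-dimethyl-5-(triisopropylsilyloxy)-2H-chromene, via o-allenylphenol 7 (not isolated)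
Conditions: N,N-diethylaniline, 180 °C
Reagents that add atoms: none
Why: The aromatic propargyl Claisen rearrangement can only go to the free ortho carbon between the two oxygens, and the o-allenylphenol 7 should close by 1,5-hydrogen shift and oxa-6π electrocyclisation to the 2,2-dimethylchromene.

Step 5
Reactants: 8 8-bromo-2,2-dimethyl-5-(triisopropylsilyloxy)-2H-chromene
Product: 11 2,2-dimethyl-5-(triisopropylsilyloxy)-2H-chromene-8-carboximidamide hydrochloride, via aryllithium 9 (not isolated), via lithium bis(trimethylsilyl)amidinate 10 (not isolated)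
Conditions: n-BuLi, THF, −78 °C; TMSN=C=NTMS, −78 °C → rt; HCl/EtOH, 0 °C
Reagents that add atoms: N,N'-bis(trimethylsilyl)carbodiimide, C[Si](C)(C)N=C=N[Si](C)(C)C; hydrogen chloride, Cl
Why: Bromine–lithium exchange and addition of aryllithium 9 to the carbodiimide carbon should give amidinate 10, which ethanolic HCl desilylates to the amidinium chloride (amidine synthesis from an organolithium and a carbodiimide).

Step 6
Reactants: 11 2,2-dimethyl-5-(triisopropylsilyloxy)-2H-chromene-8-carboximidamide hydrochloride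
Product: 12 3-chloro-3-[2,2-dimethyl-5-(triisopropylsilyloxy)-2H-chromen-8-yl]-3H-diazirine
Conditions: aq. NaOCl, LiCl, DMSO/pentane, 0 °C → rt; used at once as a solution
Reagents that add atoms: sodium hypochlorite, [Na+].[O-]Cl; lithium chloride, [Li+].[Cl-]
Why: Graham oxidation, in which hypochlorite N-chlorinates the amidine, base closes the N–N bond and chloride returns to carbon to give the 3-aryl-3-chlorodiazirine.

Step 7
Reactants: 2 3,4,6-tris(tert-butyldimethylsilyloxy)-1-benzofuran; 12 3-chloro-3-[2,2-dimethyl-5-(triisopropylsilyloxy)-2H-chromen-8-yl]-3H-diazirine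
Product: 16 5,7-bis(tert-butyldimethylsilyloxy)-3-[2,2-dimethyl-5-(triisopropylsilyloxy)-2H-chromen-8-yl]-4H-chromen-4-one, via aryl(chloro)carbene 13 (not isolated), via chlorocyclopropane adduct 14 (not isolated), via 4-silyloxychromenylium chloride 15 (not isolated)
Conditions: 2 (1.5 equiv), Na2CO3, MeCN/toluene, 40 °C, dark
Reagents that add atoms: none
Why: Proposed new method: mild thermolysis of 12 should release N2 and carbene 13, which adds in a (2+1) cheletropic closure to the doubly oxygen-activated benzofuran C2=C3 enol-ether bond of 2 to give the fused chlorocyclopropane 14; ionisation of the C–Cl bond coupled to disrotatory 2π-electrocyclic opening of the former C2–C3 bond then turns the five-membered ring into the six-membered, aromatic 4-silyloxychromenylium chloride 15, which loses TBSCl to isoflavone 16. The closest known reaction types are the Ciamician–Dennstedt-type carbon-atom insertion of chlorodiazirine-derived aryl(chloro)carbenes into indoles and pyrroles and the dihalocarbene ring expansion of cyclic silyl enol ethers to 2-haloenones; the pairing of an aryl(chloro)carbene with a 3-silyloxybenzofuran is the untested part. The only ring closed is the transient cyclopropane, and the six-membered ring arises from its opening and not from a cyclisation; no stereocentre is formed, because the inserted carbon (C3 of the chromenone) leaves the step sp2-hybridised and is made stereogenic in step 9. The step needs chemoselectivity for the enol ether over the chromene C3=C4 double bond of 12, which the much higher nucleophilicity of the O–C=C–O unit and the excess of 2 should secure. It also needs cleavage of the former C2–C3 bond and no other, which is fixed because the leaving chloride sits on the inserted carbon opposite that bond. A cyclopropane epimer with exo chlorine, which cannot open directly in the fused system, is expected to equilibrate through reversible zwitterionic opening of the donor-substituted ring.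

Step 8
Reactants: 16 5,7-bis(tert-butyldimethylsilyloxy)-3-[2,2-dimethyl-5-(triisopropylsilyloxy)-2H-chromen-8-yl]-4H-chromen-4-one
Product: 18 allyl 5,7-bis(tert-butyldimethylsilyloxy)-3-[2,2-dimethyl-5-(triisopropylsilyloxy)-2H-chromen-8-yl]-2H-chromen-4-yl carbonate, via lithium enolate 17 (not isolated)
Conditions: L-Selectride, THF, −78 °C; then allyl chloroformate, −78 → 0 °C
Reagents that add atoms: allyl chloroformate, C=CCOC(=O)Cl
Why: Conjugate hydride addition to the chromone enone should give enolate 17, which the chloroformate O-acylates at −78 °C before the neighbouring 5-O-silyl group can migrate (reductive enolate trapping).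

Step 9
Reactants: 18 allyl 5,7-bis(tert-butyldimethylsilyloxy)-3-[2,2-dimethyl-5-(triisopropylsilyloxy)-2H-chromen-8-yl]-2H-chromen-4-yl carbonate
Product: 19 (3R)-5,7-bis(tert-butyldimethylsilyloxy)-3-[2,2-dimethyl-5-(triisopropylsilyloxy)-2H-chromen-8-yl]-2,3-dihydro-4H-chromen-4-one
Conditions: Pd2(dba)3 (cat.), (CF3)3-t-Bu-PHOX (cat.), Meldrum's acid, 1,4-dioxane, 40 °C
Reagents that add atoms: none
Why: Palladium-catalysed decarboxylative asymmetric protonation, in which oxidative addition and loss of CO2 give a chiral PHOX–Pd(allyl) enolate and Meldrum's acid protonates one face of C3 under ligand control while carrying off the allyl group, so C3 is set as R from an achiral precursor; the ligand antipode that leads to the 3R series is the one to be used.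

Step 10
Reactants: 19 (3R)-5,7-bis(tert-butyldimethylsilyloxy)-3-[2,2-dimethyl-5-(triisopropylsilyloxy)-2H-chromen-8-yl]-2,3-dihydro-4H-chromen-4-one
Product: 20 (3R)-5,7-dihydroxy-3-(5-hydroxy-2,2-dimethyl-2H-chromen-8-yl)-2,3-dihydro-4H-chromen-4-one
Conditions: TBAF, AcOH, THF, 0 °C
Reagents that add atoms: none
Why: Fluoride cleavage of the three aryl silyl ethers, buffered with acetic acid so that no free phenoxide or enolate should epimerise the α-aryl ketone at C3 (desilylation).

Compound list
1 | 4,6-dihydroxy-1-benzofuran-3(2H)-one | O=C1COc2cc(O)cc(O)c12 | starting material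
2 | 3,4,6-tris(tert-butyldimethylsilyloxy)-1-benzofuran | CC(C)(C)[Si](C)(C)Oc1coc2cc(O[Si](C)(C)C(C)(C)C)cc(O[Si](C)(C)C(C)(C)C)c12 | intermediate
3 | 4-bromobenzene-1,3-diol | Oc1ccc(Br)c(O)c1 | starting material
4 | 2-bromo-5-(triisopropylsilyloxy)phenol | Oc1cc(O[Si](C(C)C)(C(C)C)C(C)C)ccc1Br | intermediate
5 | 3-chloro-3-methylbut-1-yne | CC(C)(Cl)C#C | starting material
6 | [4-bromo-3-(2-methylbut-3-yn-2-yloxy)phenoxy]triisopropylsilane | C#CC(C)(C)Oc1cc(O[Si](C(C)C)(C(C)C)C(C)C)ccc1Br | intermediate
7 | 6-bromo-2-(3-methylbuta-1,2-dien-1-yl)-3-(triisopropylsilyloxy)phenol (o-allenylphenol) | Oc1c(Br)ccc(O[Si](C(C)C)(C(C)C)C(C)C)c1C=C=C(C)C | intermediate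
8 | 8-bromo-2,2-dimethyl-5-(triisopropylsilyloxy)-2H-chromene | CC1(C)C=Cc2c(O[Si](C(C)C)(C(C)C)C(C)C)ccc(Br)c2O1 | intermediate
9 | [2,2-dimethyl-5-(triisopropylsilyloxy)-2H-chromen-8-yl]lithium (aryllithium) | CC1(C)C=Cc2c(O[Si](C(C)C)(C(C)C)C(C)C)ccc([Li])c2O1 | intermediate
10 | lithium N,N'-bis(trimethylsilyl)-2,2-dimethyl-5-(triisopropylsilyloxy)-2H-chromene-8-carboximidamidate | CC1(C)C=Cc2c(O[Si](C(C)C)(C(C)C)C(C)C)ccc(C(=N[Si](C)(C)C)N([Li])[Si](C)(C)C)c2O1 | intermediate
11 | 2,2-dimethyl-5-(triisopropylsilyloxy)-2H-chromene-8-carboximidamide hydrochloride | Cl.CC1(C)C=Cc2c(O[Si](C(C)C)(C(C)C)C(C)C)ccc(C(N)=N)c2O1 | intermediate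
12 | 3-chloro-3-[2,2-dimethyl-5-(triisopropylsilyloxy)-2H-chromen-8-yl]-3H-diazirine | CC1(C)C=Cc2c(O[Si](C(C)C)(C(C)C)C(C)C)ccc(C3(Cl)N=N3)c2O1 | intermediate
13 | chloro[2,2-dimethyl-5-(triisopropylsilyloxy)-2H-chromen-8-yl]carbene | CC1(C)C=Cc2c(O[Si](C(C)C)(C(C)C)C(C)C)ccc([C]Cl)c2O1 | intermediate
14 | 1-chloro-1-[2,2-dimethyl-5-(triisopropylsilyloxy)-2H-chromen-8-yl]-4,6,6b-tris(tert-butyldimethylsilyloxy)-1a,6b-dihydro-1H-cyclopropa[b][1]benzofuran (chlorocyclopropane adduct) | CC(C)(C)[Si](C)(C)OC12c3c(O[Si](C)(C)C(C)(C)C)cc(O[Si](C)(C)C(C)(C)C)cc3OC1C2(Cl)c1ccc(O[Si](C(C)C)(C(C)C)C(C)C)c2C=CC(C)(C)Oc12 | intermediate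
15 | 4,5,7-tris(tert-butyldimethylsilyloxy)-3-[2,2-dimethyl-5-(triisopropylsilyloxy)-2H-chromen-8-yl]chromenylium chloride | [Cl-].CC(C)(C)[Si](C)(C)Oc1c(-c2ccc(O[Si](C(C)C)(C(C)C)C(C)C)c3C=CC(C)(C)Oc23)c[o+]c2cc(O[Si](C)(C)C(C)(C)C)cc(O[Si](C)(C)C(C)(C)C)c12 | intermediate
16 | 5,7-bis(tert-butyldimethylsilyloxy)-3-[2,2-dimethyl-5-(triisopropylsilyloxy)-2H-chromen-8-yl]-4H-chromen-4-one | CC1(C)C=Cc2c(O[Si](C(C)C)(C(C)C)C(C)C)ccc(C3=COc4cc(O[Si](C)(C)C(C)(C)C)cc(O[Si](C)(C)C(C)(C)C)c4C3=O)c2O1 | intermediate
17 | lithium 5,7-bis(tert-butyldimethylsilyloxy)-3-[2,2-dimethyl-5-(triisopropylsilyloxy)-2H-chromen-8-yl]-2H-chromen-4-olate | CC1(C)C=Cc2c(O[Si](C(C)C)(C(C)C)C(C)C)ccc(C3=C(O[Li])c4c(O[Si](C)(C)C(C)(C)C)cc(O[Si](C)(C)C(C)(C)C)cc4OC3)c2O1 | intermediate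
18 | allyl 5,7-bis(tert-butyldimethylsilyloxy)-3-[2,2-dimethyl-5-(triisopropylsilyloxy)-2H-chromen-8-yl]-2H-chromen-4-yl carbonate | CC1(C)C=Cc2c(O[Si](C(C)C)(C(C)C)C(C)C)ccc(C3=C(OC(=O)OCC=C)c4c(O[Si](C)(C)C(C)(C)C)cc(O[Si](C)(C)C(C)(C)C)cc4OC3)c2O1 | intermediate
19 | (3R)-5,7-bis(tert-butyldimethylsilyloxy)-3-[2,2-dimethyl-5-(triisopropylsilyloxy)-2H-chromen-8-yl]-2,3-dihydro-4H-chromen-4-one | CC1(C)C=Cc2c(O[Si](C(C)C)(C(C)C)C(C)C)ccc([C@@H]3COc4cc(O[Si](C)(C)C(C)(C)C)cc(O[Si](C)(C)C(C)(C)C)c4C3=O)c2O1 | intermediate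
20 | (3R)-5,7-dihydroxy-3-(5-hydroxy-2,2-dimethyl-2H-chromen-8-yl)-2,3-dihydro-4H-chromen-4-one | CC1(C)C=Cc2c(O)ccc([C@@H]3COc4cc(O)cc(O)c4C3=O)c2O1 | target

Total step count: 10. Longest linear sequence: 9 steps (steps 2 to 10, from 3 to 20).

Steps most likely to fail

Step 7. The free carbene may be consumed by cyclopropanation of the chromene double bond of a second molecule, or the carbene–enol ether adduct may collapse without ring opening to the non-expanded 2-benzylidene isomer. The fallback keeps the one-carbon ring expansion but carries it out with known chemistry and moves the aryl–C3 bond to a cross-coupling; it sets out from 2 and 8 and comes back at 16. Dibromocarbene (CHBr3, KOt-Bu, hexane, −30 °C → rt) should add to the enol ether of 2 and the adduct should open with loss of the silyl bromide to 3-bromo-5,7-bis(tert-butyldimethylsilyloxy)-4H-chromen-4-one F1. Bromide 8 would be converted by bromine–lithium exchange and quench with isopropoxy pinacol borane into 2-[2,2-dimethyl-5-(triisopropylsilyloxy)-2H-chromen-8-yl]-4,4,5,5-tetramethyl-1,3,2-dioxaborolane F2. Suzuki–Miyaura coupling of F1 with F2 (Pd(OAc)2/SPhos, K3PO4, toluene, 60 °C) should then give isoflavone 16.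

Step 6. Hypochlorite may attack the chromene double bond or chlorinate the electron-rich ring faster than it builds the diazirine. The fallback postpones the chromene unsaturation, which also removes the competing alkene from the carbene step; it sets out from 11 and comes back at 16. Hydrogenation of 11 (H2, Pd/C, MeOH) should give 2,2-dimethyl-5-(triisopropylsilyloxy)chromane-8-carboximidamide hydrochloride F3. Graham oxidation as in step 6 would give 3-chloro-3-[2,2-dimethyl-5-(triisopropylsilyloxy)chroman-8-yl]-3H-diazirine F4. Carbene insertion into 2 as in step 7 would give 5,7-bis(tert-butyldimethylsilyloxy)-3-[2,2-dimethyl-5-(triisopropylsilyloxy)chroman-8-yl]-4H-chromen-4-one F5. DDQ dehydrogenation of the 2,2-dimethylchroman (dioxane, 80 °C), at a stage where no stereocentre is at risk, should then give 16.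

Step 9. Facial selectivity in the protonation of the hindered, tetrasubstituted palladium enolate may be poor, or C-allylation may compete with protonation. The fallback replaces enolate protonation by a reduction under dynamic kinetic resolution; it sets out from 16, bypasses 18 and comes back at 19. Asymmetric transfer hydrogenation (RuCl(p-cymene)[(R,R)-TsDPEN], HCO2H/Et3N, EtOAc, 40 °C) should reduce the C2=C3 bond and then the ketone of the racemising isoflavanone, funnelling it into (3R,4R)-5,7-bis(tert-butyldimethylsilyloxy)-3-[2,2-dimethyl-5-(triisopropylsilyloxy)-2H-chromen-8-yl]chroman-4-ol F6 with the aryl and hydroxyl groups cis. Dess–Martin oxidation (NaHCO3, CH2Cl2, 0 °C) of the benzylic alcohol should restore the ketone without touching C3 and give 19.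

Further compounds
F1 | step 7 | 3-bromo-5,7-bis(tert-butyldimethylsilyloxy)-4H-chromen-4-one | O=C1C(Br)=COc2cc(O[Si](C)(C)C(C)(C)C)cc(O[Si](C)(C)C(C)(C)C)c12
F2 | step 7 | 2-[2,2-dimethyl-5-(triisopropylsilyloxy)-2H-chromen-8-yl]-4,4,5,5-tetramethyl-1,3,2-dioxaborolane | CC1(C)C=Cc2c(O[Si](C(C)C)(C(C)C)C(C)C)ccc(B3OC(C)(C)C(C)(C)O3)c2O1
F3 | step 6 | 2,2-dimethyl-5-(triisopropylsilyloxy)chromane-8-carboximidamide hydrochloride | Cl.CC1(C)CCc2c(O[Si](C(C)C)(C(C)C)C(C)C)ccc(C(N)=N)c2O1
F4 | step 6 | 3-chloro-3-[2,2-dimethyl-5-(triisopropylsilyloxy)chroman-8-yl]-3H-diazirine | CC1(C)CCc2c(O[Si](C(C)C)(C(C)C)C(C)C)ccc(C3(Cl)N=N3)c2O1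
F5 | step 6 | 5,7-bis(tert-butyldimethylsilyloxy)-3-[2,2-dimethyl-5-(triisopropylsilyloxy)chroman-8-yl]-4H-chromen-4-one | CC1(C)CCc2c(O[Si](C(C)C)(C(C)C)C(C)C)ccc(C3=COc4cc(O[Si](C)(C)C(C)(C)C)cc(O[Si](C)(C)C(C)(C)C)c4C3=O)c2O1
F6 | step 9 | (3R,4R)-5,7-bis(tert-butyldimethylsilyloxy)-3-[2,2-dimethyl-5-(triisopropylsilyloxy)-2H-chromen-8-yl]chroman-4-ol | CC1(C)C=Cc2c(O[Si](C(C)C)(C(C)C)C(C)C)ccc([C@@H]3COc4cc(O[Si](C)(C)C(C)(C)C)cc(O[Si](C)(C)C(C)(C)C)c4[C@@H]3O)c2O1
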